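Monday's run, which reports Tgt up to 10.0 min and nothing of Sid, cannot say what becomes of Tgt once it is made, so I asked first how long the making lasts.

in all of them: Sbt 20 mM

| run | Cat | remark | time |
|---|---|---|---|
| Monday's | 0.02 mol% | run made earlier |  |
| ash | 0.01 mol% |  | 1.5 h |
| larch | 0.01 mol% |  | 5.0 h |
| birch | 0.01 mol% |  | 15 h |

Monday's run (percent of the Sbt charged)

| time / min | Tgt / % |
|---|---|
| 0.667 | 4 |
| 1.33 | 1 |
| 2.00 | 3 |
| 3.00 | 8 |
| 5.00 | 11 |
| 10.0 | 29 |

(scatter of a reading: 2 percentage points)

- the numbers in the tables scatter by 2 percentage points (one standard deviation)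
- no earlier run changes the charge of Cat; that part of a forecast is a guess

- which of the two there is more of at the end, ash (Tgt / Sid)
- which of the two there is more of at the end, larch (Tgt / Sid)
- which of the two there is more of at the end, birch (Tgt / Sid)
- final Tgt, as a percentage of the Sbt charged, in ash
- final Tgt, as a percentage of the Sbt charged, in larch
- final Tgt, as a percentage of the Sbt charged, in birch

I began with the balance of Cat, the reagent charged in the smaller amount. I took it that making Tgt does not spend Cat, so each Cat has to turn over many Sbt, and Monday's run gives the pace of that work. Monday's Cat, at 0.02 mol%, had made 29% by 10.0 min. I assumed that the pace follows the amount of Cat, which is a guess, since no run changes it. By my estimate, with that pace held straight, the 0.01 mol% of ash, larch and birch needs 69.0 min to turn over the whole charge of Sbt once. I called this the filling time: the time for the charge to pass through Cat at Monday's average pace, scaled by the ratio of loadings.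

I then ran the flask slowly in my head. In the first instants Cat meets the full 20 mM of Sbt, and Monday's earliest readings, 4% and 1%, stand against a scatter of 2 percentage points, so I read nothing from them. In the middle, making Tgt is the one step I can see, and the straight pace uses half of the Sbt in 34.5 min. By the end of the filling time the straight pace has, on paper, passed the whole charge through Cat, and what happens to Tgt and Cat after that does not stand in Monday's readings. Ash stops 0.351 h past that point, larch 3.85 h and birch 13.9 h, all unread hours. So I committed to most of the charge having reacted in ash, and I gave larch and birch no number of my own.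

The forecast named Tgt the larger in ash, Tgt in larch and Tgt in birch, with Tgt at 65%, 72% and 68%, and it noted that “a slow Tgt-to-Sid step would hurt most at 15 h”.

The flasks gave Tgt 59.1% and Sid 26.0% in ash, Tgt 23.5% and Sid 75.8% in larch, and Tgt 9.27% and Sid 90.7% in birch.

    Sbt + Cat → Tgt + Cat, rate k1*[Sbt]*[Cat]/(1 + ([Sbt]/Km1) + ([Sbt]/Ksi1)^2) (0.0503 M, 13.2 mM, k = 521 L mol⁻¹ s⁻¹)
    Tgt ⇌ Sid (K = 10.0, k = 1.15 × 10⁻⁴ s⁻¹)
    2 Cat → Zet (k = 73.9 L mol⁻¹ s⁻¹)

The straight pace ran ahead of ash: at 0.750 h it leaves 34.8% of the Sbt, but the flask held more, 41.3%, with 44.4% of the Cat already Zet. The neighbouring flask is larch read at 80 min, which is 1.16 filling times. There 18.6% of the Sbt still stood, 41.3% of the Cat remained, and Tgt was 59.3%, more than the 23.5% of larch at 5.0 h.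

The earlier runs and the new flask are calculated for substances that don't exist; the scatter is artificial.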